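**Retrosynthetic overview**
- The target is reached from its aryl triisopropylsilyl ether by fluoride desilylation (last step).
- Key disconnection: the C1–C6 and C4–C5 bonds of the cyclohexa-2,5-dienone. Methoxyacetylene is inserted by zerovalent nickel into the acyl–C4 σ bond of (4S)-2-allyl-4-methoxy-4-(sec-alkyl)cyclobut-2-en-1-one (formal [4+2], four-membered ring to six-membered ring, C4 carried over with retention).
- Enabling feature: in the six-membered ring the carbonyl carbon C1 and the fully substituted C4 (OMe, side chain, no H) are para. Joining them directly gives a cyclobutenone whose strained C1–C4 bond is the one a low-valent metal opens, and because C4 has no hydrogen the insertion product cannot aromatise and stays the cross-conjugated dienone.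
- The cyclobutenone comes from a squarate-derived 3-allylcyclobutenone mono-ketal of (S,S)-hydrobenzoin and a configurationally defined secondary alkyllithium (from (S)-propylene oxide, iodide with inversion, iodine–lithium exchange with retention). The ketal sets C4 and is then hydrolysed to the ring carbonyl.
- Ring order: the four-membered ring is bought as diisopropyl squarate, the arene is bought, and the six-membered dienone ring is formed last (step 10).

Key step: step 10

Assumption: in step 7 the spiro-ketal is taken to steer the organolithium to the carbonyl face anti to the phenyl group that flanks the carbonyl, which for the (S,S)-diol gives (S) at the new carbinol carbon; should the sense prove opposite, (R,R)-hydrobenzoin is used in step 2 and nothing else changes.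

**Step 1**
Reactants: 1 diisopropyl squarate
Product: 2 4-hydroxy-2,3-diisopropoxycyclobut-2-en-1-one (racemic)
Conditions: LiAlH(O-t-Bu)3, THF, −78 °C; aq. NH4Cl
Reagents that add atoms: none
Why: 1,2-reduction of one of the two equivalent vinylogous ester carbonyls by the hindered hydride LiAlH(O-t-Bu)3 stops at the 4-hydroxycyclobutenone (known semisquarate chemistry); the carbinol center is racemic and is erased in step 2.

**Step 2**
Reactants: 2 4-hydroxy-2,3-diisopropoxycyclobut-2-en-1-one; 3 (1S,2S)-1,2-diphenylethane-1,2-diol
Product: 4 (6S,7S)-3-isopropoxy-6,7-diphenyl-5,8-dioxaspiro[3.4]oct-2-en-1-one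
Conditions: BF3·OEt2 (20 mol %), 4 Å molecular sieves, CH2Cl2, 0 °C
Reagents that add atoms: none
Why: Lewis-acid ionisation of the carbinol gives an isopropoxy-stabilised cyclobutenyl cation that the diol should capture at the isopropoxy-bearing carbon next to the carbonyl, the second hydroxyl then displacing isopropanol to close the spiro-dioxolane (regiospecific cyclobutenedione mono-ketal formation); the two diol centers are bought and, the diol being C2-symmetric, the spiro carbon is not a stereocenter.

**Step 3**
Reactants: 4 (6S,7S)-3-isopropoxy-6,7-diphenyl-5,8-dioxaspiro[3.4]oct-2-en-1-one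
Product: 6 (6S,7S)-3-allyl-6,7-diphenyl-5,8-dioxaspiro[3.4]oct-2-en-1-one, via tertiary alcohol 5 (not isolated)
Conditions: allylmagnesium bromide, THF, −78 °C; then 1 M aq. HCl, 0 °C
Reagents that add atoms: allylmagnesium bromide, C=CC[Mg]Br; water, O
Why: Stork–Danheiser 1,3-carbonyl transposition, in which 1,2-addition of the allyl Grignard reagent to the vinylogous ester carbonyl and acid-promoted loss of water and isopropanol from the tertiary alcohol give the 3-allyl enone (direct addition–elimination at the isopropoxy carbon would give the same product), while the electron-poor dioxolane should survive cold dilute acid.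

**Step 4**
Reactants: 7 4-bromo-2-methoxyphenol
Product: 8 (4-bromo-2-methoxyphenoxy)triisopropylsilane
Conditions: TIPSCl, imidazole, DMF, rt
Reagents that add atoms: triisopropylsilyl chloride (TIPSCl), CC(C)[Si](Cl)(C(C)C)C(C)C
Why: Standard silylation of a phenol; the bulky aryl silyl ether should survive Grignard formation and t-BuLi at low temperature and leaves with fluoride at the end.

**Step 5**
Reactants: 8 (4-bromo-2-methoxyphenoxy)triisopropylsilane; 9 (S)-propylene oxide
Product: 11 (2S)-1-[3-methoxy-4-(triisopropylsilyloxy)phenyl]propan-2-ol, via arylmagnesium bromide 10 (not isolated)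
Conditions: Mg, THF, reflux; then CuI (10 mol %), 9, −30 → 0 °C; aq. NH4Cl
Reagents that add atoms: none
Why: Copper-catalysed SN2 opening of the epoxide by the aryl Grignard reagent at the unsubstituted carbon, so the stereocenter of (S)-propylene oxide is not touched and becomes the (S)-carbinol.

**Step 6**
Reactants: 11 (2S)-1-[3-methoxy-4-(triisopropylsilyloxy)phenyl]propan-2-ol
Product: 12 [4-[(2R)-2-iodopropyl]-2-methoxyphenoxy]triisopropylsilane
Conditions: I2, PPh3, imidazole, CH2Cl2, −10 → 0 °C
Reagents that add atoms: iodine, II
Why: Appel-type iodination, in which iodide displaces the alkoxyphosphonium leaving group by SN2 with inversion to give the (R)-iodide, the cold non-ionising medium being chosen to keep aryl participation and iodide exchange slow.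

**Step 7**
Reactants: 12 [4-[(2R)-2-iodopropyl]-2-methoxyphenoxy]triisopropylsilane; 6 (6S,7S)-3-allyl-6,7-diphenyl-5,8-dioxaspiro[3.4]oct-2-en-1-one
Product: 15 (1S,6S,7S)-3-allyl-1-methoxy-1-{(2R)-1-[3-methoxy-4-(triisopropylsilyloxy)phenyl]propan-2-yl}-6,7-diphenyl-5,8-dioxaspiro[3.4]oct-2-ene, via secondary alkyllithium 13 (not isolated), via lithium alkoxide 14 (not isolated)
Conditions: t-BuLi (2.2 equiv), pentane/Et2O, −100 °C (12 added to t-BuLi); then 6, −100 → −78 °C; then MeOTf, −78 → −20 °C
Reagents that add atoms: methyl trifluoromethanesulfonate (MeOTf), COS(=O)(=O)C(F)(F)F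
Why: Iodine–lithium exchange at −100 °C is known to give secondary alkyllithiums with retention that hold their configuration long enough to be trapped by ketones with retention, which fixes the side-chain center as (R); 1,2-addition to the strained enone carbonyl should occur on the face anti to the phenyl group of the spiro-ketal that flanks the carbonyl (chiral α-keto acetal control), which sets C4 as (S), and the lithium alkoxide is O-methylated by MeOTf in the cold before the cyclobutenoxide can ring-open.

**Step 8**
Reactants: 15 (1S,6S,7S)-3-allyl-1-methoxy-1-{(2R)-1-[3-methoxy-4-(triisopropylsilyloxy)phenyl]propan-2-yl}-6,7-diphenyl-5,8-dioxaspiro[3.4]oct-2-ene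
Product: 16 (4S)-4-methoxy-4-{(2R)-1-[3-methoxy-4-(triisopropylsilyloxy)phenyl]propan-2-yl}-2-(prop-2-en-1-yl)cyclobut-2-en-1-one
Conditions: 2 M aq. HCl, THF, 0 °C → rt
Reagents that add atoms: water, O
Why: Acid hydrolysis of the dioxolane through an oxygen-stabilised allylic oxocarbenium ion unmasks the ring carbonyl and returns the diol, while the tertiary methyl ether, which has no second oxygen to assist ionisation, and the aryl silyl ether should survive; no stereocenter is touched.

**Step 9**
Reactants: 17 2-chloro-1,1-dimethoxyethane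
Product: 19 methoxyacetylene, via sodium methoxyacetylide 18 (not isolated)
Conditions: NaNH2 (3 equiv), liquid NH3, −33 °C; then cold saturated aq. NaCl, distillation into a cold trap
Reagents that add atoms: none
Why: Classical alkoxyacetylene synthesis, in which sodium amide effects two eliminations (methanol, then hydrogen chloride) from the α-chloro acetal and holds the product as its sodium acetylide until the aqueous quench, from which the volatile alkyne is distilled.

**Step 10**
Reactants: 16 (4S)-4-methoxy-4-{(2R)-1-[3-methoxy-4-(triisopropylsilyloxy)phenyl]propan-2-yl}-2-(prop-2-en-1-yl)cyclobut-2-en-1-one; 19 methoxyacetylene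
Product: 20 (4S)-4,5-dimethoxy-4-{(2R)-1-[3-methoxy-4-(triisopropylsilyloxy)phenyl]propan-2-yl}-2-(prop-2-en-1-yl)cyclohexa-2,5-dien-1-one
Conditions: Ni(COD)2 (10 mol %), Et2O, 0 °C, 19 (3 equiv) added slowly
Reagents that add atoms: none
Why: Proposed new method: zerovalent nickel should add oxidatively into the strained acyl–C4 σ bond of 16 to give a five-membered acyl(alkyl)nickel ring (the σ form of an η4-vinylketene complex), methoxyacetylene should insert syn into the Ni–acyl bond with the acyl carbon going to the nucleophilic CH terminus and nickel to the methoxy-bearing carbon, and C(sp2)–C(sp3) reductive elimination from the seven-membered nickelacycle should then close the C4–C5 bond and return zerovalent nickel. The closest known reaction types are the nickel-catalysed synthesis of phenols from cyclobutenones and alkynes and the nickel-catalysed [4+2] ring expansion of cyclobutanones and azetidin-3-ones with alkynes, which are not known for a cyclobutenone whose C4 is fully substituted or for an alkynyl ether. The six-membered ring is closed as a formal [4+2] (a 2π component inserted into a σ bond), the last event being reductive elimination and not a pericyclic closure. No stereocenter is created: the quaternary C4 is carried over with retention, because nickel replaces C1 and is then replaced by C5 on the same face of C4 (the η3-allyl form keeps the metal on that face, and at 0 °C no free vinylketene should form by thermal ring opening), and the side-chain center is untouched. The step needs cleavage of C1–C4 and not C1–C2 (only C1–C4 is the strained allylic σ bond), one sense of alkyne insertion (fixed by the polarisation of the ynol ether, whose CH carbon is the nucleophilic end) and chemoselectivity over the allyl group and over alkyne oligomerisation (slow addition of 19 keeps the alkyne concentration low). Because C4 bears no hydrogen the product cannot tautomerise to a phenol and stays the cross-conjugated dienone.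

**Step 11**
Reactants: 20 (4S)-4,5-dimethoxy-4-{(2R)-1-[3-methoxy-4-(triisopropylsilyloxy)phenyl]propan-2-yl}-2-(prop-2-en-1-yl)cyclohexa-2,5-dien-1-one
Product: 21 (4S)-4-[(2R)-1-(4-hydroxy-3-methoxyphenyl)propan-2-yl]-4,5-dimethoxy-2-(prop-2-en-1-yl)cyclohexa-2,5-dien-1-one
Conditions: TBAF, AcOH, THF, 0 °C
Reagents that add atoms: none
Why: Fluoride cleavage of the aryl silyl ether, buffered by acetic acid so that the phenoxide is protonated at once and the base-sensitive vinylogous ester dienone is not exposed to basic fluoride; no stereocenter is touched.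

**Compound list**
1 | diisopropyl squarate (3,4-diisopropoxycyclobut-3-ene-1,2-dione) | CC(C)OC1=C(OC(C)C)C(=O)C1=O | starting material
2 | 4-hydroxy-2,3-diisopropoxycyclobut-2-en-1-one (racemic) | CC(C)OC1=C(OC(C)C)C(O)C1=O | intermediate
3 | (1S,2S)-1,2-diphenylethane-1,2-diol ((S,S)-hydrobenzoin) | O[C@@H](c1ccccc1)[C@@H](O)c1ccccc1 | starting material
4 | (6S,7S)-3-isopropoxy-6,7-diphenyl-5,8-dioxaspiro[3.4]oct-2-en-1-one | CC(C)OC1=CC(=O)C12O[C@@H](c3ccccc3)[C@H](c3ccccc3)O2 | intermediate
5 | (6S,7S)-1-allyl-3-isopropoxy-6,7-diphenyl-5,8-dioxaspiro[3.4]oct-2-en-1-ol (either C1 epimer, not isolated) | C=CCC1(O)C=C(OC(C)C)C12O[C@@H](c3ccccc3)[C@H](c3ccccc3)O2 | intermediate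
6 | (6S,7S)-3-allyl-6,7-diphenyl-5,8-dioxaspiro[3.4]oct-2-en-1-one | C=CCC1=CC(=O)C12O[C@@H](c3ccccc3)[C@H](c3ccccc3)O2 | intermediate
7 | 4-bromo-2-methoxyphenol | COc1cc(Br)ccc1O | starting material
8 | (4-bromo-2-methoxyphenoxy)triisopropylsilane | COc1cc(Br)ccc1O[Si](C(C)C)(C(C)C)C(C)C | intermediate
9 | (S)-propylene oxide ((2S)-2-methyloxirane) | C[C@H]1CO1 | starting material
10 | [3-methoxy-4-(triisopropylsilyloxy)phenyl]magnesium bromide (not isolated) | COc1cc([Mg]Br)ccc1O[Si](C(C)C)(C(C)C)C(C)C | intermediate
11 | (2S)-1-[3-methoxy-4-(triisopropylsilyloxy)phenyl]propan-2-ol | C[C@H](O)Cc1ccc(O[Si](C(C)C)(C(C)C)C(C)C)c(OC)c1 | intermediate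
12 | [4-[(2R)-2-iodopropyl]-2-methoxyphenoxy]triisopropylsilane | C[C@@H](I)Cc1ccc(O[Si](C(C)C)(C(C)C)C(C)C)c(OC)c1 | intermediate
13 | {(2R)-1-[3-methoxy-4-(triisopropylsilyloxy)phenyl]propan-2-yl}lithium (not isolated) | C[C@@H]([Li])Cc1ccc(O[Si](C(C)C)(C(C)C)C(C)C)c(OC)c1 | intermediate
14 | lithium (1S,6S,7S)-3-allyl-1-{(2R)-1-[3-methoxy-4-(triisopropylsilyloxy)phenyl]propan-2-yl}-6,7-diphenyl-5,8-dioxaspiro[3.4]oct-2-en-1-olate (not isolated) | [Li+].C=CCC1=C[C@@]([O-])([C@H](C)Cc2ccc(O[Si](C(C)C)(C(C)C)C(C)C)c(OC)c2)C12O[C@@H](c3ccccc3)[C@H](c3ccccc3)O2 | intermediate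
15 | (1S,6S,7S)-3-allyl-1-methoxy-1-{(2R)-1-[3-methoxy-4-(triisopropylsilyloxy)phenyl]propan-2-yl}-6,7-diphenyl-5,8-dioxaspiro[3.4]oct-2-ene | C=CCC1=C[C@@](OC)([C@H](C)Cc2ccc(O[Si](C(C)C)(C(C)C)C(C)C)c(OC)c2)C12O[C@@H](c3ccccc3)[C@H](c3ccccc3)O2 | intermediate
16 | (4S)-4-methoxy-4-{(2R)-1-[3-methoxy-4-(triisopropylsilyloxy)phenyl]propan-2-yl}-2-(prop-2-en-1-yl)cyclobut-2-en-1-one | C=CCC1=C[C@@](OC)([C@H](C)Cc2ccc(O[Si](C(C)C)(C(C)C)C(C)C)c(OC)c2)C1=O | intermediate
17 | 2-chloro-1,1-dimethoxyethane (chloroacetaldehyde dimethyl acetal) | COC(CCl)OC | starting material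
18 | sodium methoxyacetylide (not isolated) | [Na+].[C-]#COC | intermediate
19 | methoxyacetylene (methoxyethyne) | C#COC | intermediate
20 | (4S)-4,5-dimethoxy-4-{(2R)-1-[3-methoxy-4-(triisopropylsilyloxy)phenyl]propan-2-yl}-2-(prop-2-en-1-yl)cyclohexa-2,5-dien-1-one | C=CCC1=C[C@@](OC)([C@H](C)Cc2ccc(O[Si](C(C)C)(C(C)C)C(C)C)c(OC)c2)C(OC)=CC1=O | intermediate
21 | (4S)-4-[(2R)-1-(4-hydroxy-3-methoxyphenyl)propan-2-yl]-4,5-dimethoxy-2-(prop-2-en-1-yl)cyclohexa-2,5-dien-1-one | C=CCC1=C[C@@](OC)([C@H](C)Cc2ccc(O)c(OC)c2)C(OC)=CC1=O | target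

**Step count**
Total step count: 11. Longest linear sequence: 7 steps (4, 5, 6, 7, 8, 10, 11; the branch 1, 2, 3, 7, 8, 10, 11 is equally long).

**Steps most likely to fail**

1. Step 10 (Proposed new method). What may go wrong: nickel-mediated oligomerisation of the alkynyl ether outrunning insertion, insertion in the wrong orientation, or loss of configuration at C4 if the four-membered ring opens to a free vinylketene.
Fallback (known chemistry; sets out from iodide 12 and comes back at 20): 3,4-dimethoxyphenol is O-allylated (allyl bromide, K2CO3, acetone) to 4-(allyloxy)-1,2-dimethoxybenzene F1. Aromatic Claisen rearrangement (N,N-diethylaniline, 190 °C) should give 2-allyl-4,5-dimethoxyphenol F2, and oxidative demethylation with (NH4)2Ce(NO3)6 in MeCN/H2O should give 2-allyl-5-methoxy-1,4-benzoquinone F3. The secondary alkyllithium 13, made from 12 as in step 7, is added at −100 °C to F3, where it should attack the carbonyl next to the methoxy-bearing carbon (the other carbonyl is a vinylogous ester) to give the lithium quinolate F4. O-Methylation in the same flask with MeOTf should give 20 together with its C4 epimer F5, to be separated by chromatography. This fallback gives up control of C4.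

2. Step 7. What may go wrong: poor facial selectivity at the carbonyl of 6, because the phenyl groups of the spiro-ketal are remote from the reacting carbon.
Fallback (sets out from 2 and comes back at 16): the controlling stereocenter is placed directly on the ring. Compound 2 is hydrolysed with concentrated HCl to 3-isopropoxycyclobut-3-ene-1,2-dione F6. Enantioselective reduction of its more electrophilic carbonyl (Me-CBS oxazaborolidine, BH3·SMe2, catalyst enantiomer chosen to give the (S)-carbinol) should give (4S)-4-hydroxy-3-isopropoxycyclobut-2-en-1-one F7, which is silylated (TBSCl, imidazole) to (4S)-4-(tert-butyldimethylsilyloxy)-3-isopropoxycyclobut-2-en-1-one F8. Allylmagnesium bromide followed by dilute HCl should give, through the tertiary alcohol F9, (4R)-3-allyl-4-(tert-butyldimethylsilyloxy)cyclobut-2-en-1-one F10 by the same transposition as in step 3. Addition of 13 anti to the silyloxy group on the flat four-membered ring should give the lithium alkoxide F11, methylated with MeOTf to the methyl ether F12. HF·pyridine should remove the secondary silyl ether in the presence of the aryl silyl ether to give the cyclobutenol F13, and Dess–Martin periodinane should oxidise it to 16.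

3. Step 6. What may go wrong: erosion of configuration in the iodide through participation of the electron-rich aryl ring or through iodide exchange, and elimination to the propenylarene; any erosion is carried into 13.

**Further compounds**
F1 | step 10 | 4-(allyloxy)-1,2-dimethoxybenzene | C=CCOc1ccc(OC)c(OC)c1
F2 | step 10 | 2-allyl-4,5-dimethoxyphenol | C=CCc1cc(OC)c(OC)cc1O
F3 | step 10 | 2-allyl-5-methoxy-1,4-benzoquinone | C=CCC1=CC(=O)C(OC)=CC1=O
F4 | step 10 | lithium quinolate from 13 and F3 (both C4 epimers, side chain (2R)) | [Li+].C=CCC1=CC([O-])([C@H](C)Cc2ccc(O[Si](C(C)C)(C(C)C)C(C)C)c(OC)c2)C(OC)=CC1=O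
F5 | step 10 | (4R) epimer of 20 | C=CCC1=C[C@](OC)([C@H](C)Cc2ccc(O[Si](C(C)C)(C(C)C)C(C)C)c(OC)c2)C(OC)=CC1=O
F6 | step 7 | 3-isopropoxycyclobut-3-ene-1,2-dione | CC(C)OC1=CC(=O)C1=O
F7 | step 7 | (4S)-4-hydroxy-3-isopropoxycyclobut-2-en-1-one | CC(C)OC1=CC(=O)[C@H]1O
F8 | step 7 | (4S)-4-(tert-butyldimethylsilyloxy)-3-isopropoxycyclobut-2-en-1-one | CC(C)OC1=CC(=O)[C@H]1O[Si](C)(C)C(C)(C)C
F9 | step 7 | 1-allyl-4-(tert-butyldimethylsilyloxy)-3-isopropoxycyclobut-2-en-1-ol (either C1 epimer) | C=CCC1(O)C=C(OC(C)C)[C@@H]1O[Si](C)(C)C(C)(C)C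
F10 | step 7 | (4R)-3-allyl-4-(tert-butyldimethylsilyloxy)cyclobut-2-en-1-one | C=CCC1=CC(=O)[C@@H]1O[Si](C)(C)C(C)(C)C
F11 | step 7 | lithium alkoxide from 13 and F10 | [Li+].C=CCC1=C[C@@]([O-])([C@H](C)Cc2ccc(O[Si](C(C)C)(C(C)C)C(C)C)c(OC)c2)[C@@H]1O[Si](C)(C)C(C)(C)C
F12 | step 7 | (1R,4S)-silyl ether of the 2-allyl-4-methoxy-4-(sec-alkyl)cyclobut-2-en-1-ol | C=CCC1=C[C@@](OC)([C@H](C)Cc2ccc(O[Si](C(C)C)(C(C)C)C(C)C)c(OC)c2)[C@@H]1O[Si](C)(C)C(C)(C)C
F13 | step 7 | (1R,4S)-2-allyl-4-methoxy-4-{(2R)-1-[3-methoxy-4-(triisopropylsilyloxy)phenyl]propan-2-yl}cyclobut-2-en-1-ol | C=CCC1=C[C@@](OC)([C@H](C)Cc2ccc(O[Si](C(C)C)(C(C)C)C(C)C)c(OC)c2)[C@@H]1O
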